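## Retrosynthetic overview

1. The target comes from 14-deoxyandrographolide by late oxygenation at C7: SeO2 allylic hydroxylation, then MnO2 and a Luche reduction to set the equatorial 7R alcohol.
2. 14-Deoxyandrographolide comes from an acyclic epoxy alcohol that already carries the butenolide and a free CH2OH. One cationic, epoxide-initiated, allylsilane-terminated bicyclization closes ring A (C4–C5) and then ring B (C10–C9), and the β-silyl cation gives only the 8(17)-alkene.
3. The epoxy alcohol comes from a Z allylic alcohol by Sharpless epoxidation, which is the only source of absolute configuration.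
4. The Z allylic alcohol comes from a dienylsilane and 3-bromofuran-2(5H)-one by hydroboration and B-alkyl Suzuki coupling; the butenolide ring is bought, not made.
5. The dienylsilane comes from a terminal enynol (silylmethylcupration and vinylation), and that from geranyl chloride (ozonolysis, Still–Gennari olefination, reduction, propargylation).

Assumption: geranyl chloride, the Still–Gennari phosphonate, 1-(trimethylsilyl)propyne, Me3SiCH2MgCl, vinyl bromide and 3-bromofuran-2(5H)-one are taken as catalogue compounds.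

Labdane numbering is used for positions (C3 carbinol, C4 quaternary carbon with C18 methyl and C19 CH2OH, C10 with C20 methyl, C17 exocyclic CH2, C13–C16 butenolide).

## Route

Step 1
Reactants: 1 geranyl chloride, (2E)-1-chloro-3,7-dimethylocta-2,6-diene
Product: 2 (4E)-6-chloro-4-methylhex-4-enal
Conditions: O3 (1.0 equiv, Sudan red 7B end-point), CH2Cl2–pyridine, −78 °C; then Me2S, −78 → 20 °C
Reagents that add atoms: ozone, [O-][O+]=O
Why: Ozonolysis (Criegee cleavage) is chemoselective for the electron-rich terminal trisubstituted alkene because the 2,3-alkene is deactivated by the allylic chloride, so the E alkene and the chloride survive and no stereocentre is formed.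

Step 2
Reactants: 2 (4E)-6-chloro-4-methylhex-4-enal; 3 ethyl 2-[bis(2,2,2-trifluoroethoxy)phosphoryl]propanoate
Product: 4 ethyl (2Z,6E)-8-chloro-2,6-dimethylocta-2,6-dienoate
Conditions: KN(SiMe3)2, 18-crown-6, THF, −78 °C
Reagents that add atoms: none
Why: In the Still–Gennari variant of the Horner–Wadsworth–Emmons olefination the electron-poor phosphonate eliminates fast from the kinetic adduct and gives the Z trisubstituted enoate (ester cis to the chain), which fixes the later axial position of C19, while the allylic chloride is inert at −78 °C.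

Step 3
Reactants: 4 ethyl (2Z,6E)-8-chloro-2,6-dimethylocta-2,6-dienoate
Product: 5 (2Z,6E)-8-chloro-2,6-dimethylocta-2,6-dien-1-ol
Conditions: i-Bu2AlH (2.2 equiv), CH2Cl2, −78 °C; aq. KNa tartrate
Reagents that add atoms: none
Why: 1,2-Reduction of the enoate by the aluminium hydride gives the Z allylic alcohol without touching the allylic chloride or either alkene geometry.

Step 4
Reactants: 5 (2Z,6E)-8-chloro-2,6-dimethylocta-2,6-dien-1-ol; 6 1-(trimethylsilyl)prop-1-yne
Product: 8 (2Z,6E)-2,6-dimethylundeca-2,6-dien-10-yn-1-ol, via lithium alkoxide of the C-silylated enynol 7 (not isolated)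
Conditions: 6 (2.3 equiv), n-BuLi, THF, −78 → −20 °C; add 5, −78 → 0 °C; then MeOH, K2CO3 (0.3 equiv), 20 °C
Reagents that add atoms: none
Why: SN2 alkylation of the primary allylic chloride by the propargylic lithium reagent (the silyl group blocks the acetylenic position and suppresses allenyl products, and the hydroxyl consumes the first equivalent) followed in the same flask by methanolysis of the C(sp)–Si bond gives the 1,5-enyne with both alkene geometries intact.

Step 5
Reactants: 8 (2Z,6E)-2,6-dimethylundeca-2,6-dien-10-yn-1-ol; 9 (trimethylsilyl)methylmagnesium chloride; 10 vinyl bromide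
Product: 13 (2Z,6E,10Z)-2,6-dimethyl-10-[(trimethylsilyl)methyl]trideca-2,6,10,12-tetraen-1-ol, via alkenylcopper 11 (not isolated), via alkenylzinc bromide 12 (not isolated)
Conditions: 9 (3.0 equiv), CuBr·SMe2 (2.0 equiv), Et2O–Me2S, −30 → 20 °C; then ZnBr2, THF, Pd(PPh3)4 (5 mol%), 10, 0 → 20 °C; aq. NH4Cl
Reagents that add atoms: none
Why: Normant syn-carbocupration of the terminal alkyne puts Me3SiCH2 on the internal carbon and copper cis to it on the terminal carbon, and transmetalation to zinc followed by Negishi-type coupling with vinyl bromide proceeds with retention, so the trisubstituted allylsilane forms as one geometric isomer (CH2SiMe3 cis to the new vinyl group).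

Step 6
Reactants: 13 (2Z,6E,10Z)-2,6-dimethyl-10-[(trimethylsilyl)methyl]trideca-2,6,10,12-tetraen-1-ol; 14 3-bromofuran-2(5H)-one
Product: 16 3-[(3Z,7E,11Z)-13-hydroxy-8,12-dimethyl-4-[(trimethylsilyl)methyl]trideca-3,7,11-trien-1-yl]furan-2(5H)-one, via B-alkyl-9-BBN borane 15 (not isolated)
Conditions: 9-BBN (2.3 equiv), THF, 0 → 20 °C; then 14, PdCl2(dppf) (5 mol%), AsPh3, Cs2CO3, DMF–H2O, 20 °C
Reagents that add atoms: none
Why: 9-BBN hydroborates only the monosubstituted vinyl terminus of the diene (boron on the terminal carbon, trisubstituted alkenes inert, hydroxyl masked in situ as its borinate), and B-alkyl Suzuki–Miyaura coupling with the α-bromo butenolide forms the C12–C13 bond without disturbing any alkene geometry.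

Step 7
Reactants: 16 3-[(3Z,7E,11Z)-13-hydroxy-8,12-dimethyl-4-[(trimethylsilyl)methyl]trideca-3,7,11-trien-1-yl]furan-2(5H)-one
Product: 17 3-[(3Z,7E)-10-[(2R,3S)-3-(hydroxymethyl)-3-methyloxiran-2-yl]-8-methyl-4-[(trimethylsilyl)methyl]deca-3,7-dien-1-yl]furan-2(5H)-one
Conditions: Ti(Oi-Pr)4 (10 mol%), L-(+)-diethyl tartrate (12 mol%), t-BuOOH (2 equiv), 4 Å molecular sieves, CH2Cl2, −20 °C
Reagents that add atoms: tert-butyl hydroperoxide, CC(C)(C)OO
Why: Sharpless asymmetric epoxidation is directed by the allylic hydroxyl, so only that alkene reacts, and L-(+)-diethyl tartrate delivers oxygen to the face that gives the (2R,3S)-oxirane (labdane C3 R and C4 S, about 90% ee expected for a Z 2-methyl allylic alcohol), the sole source of absolute configuration.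

Step 8
Reactants: 17 3-[(3Z,7E)-10-[(2R,3S)-3-(hydroxymethyl)-3-methyloxiran-2-yl]-8-methyl-4-[(trimethylsilyl)methyl]deca-3,7-dien-1-yl]furan-2(5H)-one
Product: 19 14-deoxyandrographolide, (3R,4R,5S,9R,10S)-3,19-dihydroxylabda-8(17),13-dien-16,15-olide, via dichloroaluminium alkoxide 18 (not isolated)
Conditions: MeAlCl2 (3.0 equiv), CH2Cl2, −78 °C, 1 h; aq. KNa tartrate
Reagents that add atoms: none
Why: Proposed new method: MeAlCl2 first turns the free primary hydroxyl into the dichloroaluminium alkoxide 18 (methane lost, no protic acid formed), whose aluminium also binds the oxirane oxygen so that the C4–O bond ionises with backside attack by the C5=C10 alkene and the C10 cation is captured by the allylsilane through a chair–chair transition state, the β-silyl cation at C8 then losing Me3Si+ to give only the exocyclic alkene; the oxirane thus sets C4 (inversion, CH2OH axial), C5 and C10 (anti addition across the E alkene, trans-decalin) and C9 (side chain equatorial from the Z allylsilane), the closest known reaction type being the Lewis-acid-promoted epoxide-initiated cation–olefin bicyclization with allylsilane (Sakurai-type) termination, here extended to an unprotected 2,3-epoxy alcohol bearing a butenolide.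

Step 9
Reactants: 19 14-deoxyandrographolide
Product: 20 (3R,4R,5S,7S,9S,10S)-3,7,19-trihydroxylabda-8(17),13-dien-16,15-olide (axial 7-OH, the C7 epimer of the target)
Conditions: SeO2 (0.3 equiv), t-BuOOH (3 equiv), CH2Cl2, 20 °C
Reagents that add atoms: tert-butyl hydroperoxide, CC(C)(C)OO
Why: Sharpless–Umbreit allylic hydroxylation (ene reaction then [2,3]-sigmatropic shift) attacks the CH2 flank (C7) of the electron-rich exocyclic alkene and returns the double bond to C8=C17, with oxygen delivered axially to give the 7S alcohol, whose configuration is corrected in steps 10 and 11.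

Step 10
Reactants: 20 (3R,4R,5S,7S,9S,10S)-3,7,19-trihydroxylabda-8(17),13-dien-16,15-olide
Product: 21 (3R,4R,5S,9S,10R)-3,19-dihydroxy-7-oxolabda-8(17),13-dien-16,15-olide
Conditions: MnO2 (activated, 20 equiv), CH2Cl2, 20 °C
Reagents that add atoms: none
Why: Allylic oxidation with MnO2 is chemoselective for the allylic C7 alcohol (the saturated secondary C3 and primary C19 hydroxyls do not react) and erases the wrongly configured C7 centre as the exocyclic enone.

Step 11
Reactants: 21 (3R,4R,5S,9S,10R)-3,19-dihydroxy-7-oxolabda-8(17),13-dien-16,15-olide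
Product: 22 (3R,4R,5S,7R,9S,10S)-3,7,19-trihydroxylabda-8(17),13-dien-16,15-olide (target, CNP0280530.1)
Conditions: NaBH4, CeCl3·7H2O, MeOH, −78 → −40 °C
Reagents that add atoms: none
Why: In this Luche reduction, 1,2-hydride addition to the exocyclic enone with axial delivery on the face carrying the axial H5 and H9 gives the equatorial 7R alcohol cis to the C10 methyl, while CeCl3 suppresses conjugate reduction and the butenolide is untouched at low temperature.

## Compound list

1 | geranyl chloride, (2E)-1-chloro-3,7-dimethylocta-2,6-diene | CC(C)=CCC/C(C)=C/CCl | starting material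
2 | (4E)-6-chloro-4-methylhex-4-enal | O=CCC/C(C)=C/CCl | intermediate
3 | ethyl 2-[bis(2,2,2-trifluoroethoxy)phosphoryl]propanoate (Still–Gennari phosphonate) | CCOC(=O)C(C)P(=O)(OCC(F)(F)F)OCC(F)(F)F | starting material
4 | ethyl (2Z,6E)-8-chloro-2,6-dimethylocta-2,6-dienoate | CCOC(=O)/C(C)=C\CC/C(C)=C/CCl | intermediate
5 | (2Z,6E)-8-chloro-2,6-dimethylocta-2,6-dien-1-ol | OC/C(C)=C\CC/C(C)=C/CCl | intermediate
6 | 1-(trimethylsilyl)prop-1-yne | CC#C[Si](C)(C)C | starting material
7 | lithium (2Z,6E)-2,6-dimethyl-11-(trimethylsilyl)undeca-2,6-dien-10-yn-1-olate (not isolated) | [Li]OC/C(C)=C\CC/C(C)=C/CCC#C[Si](C)(C)C | intermediate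
8 | (2Z,6E)-2,6-dimethylundeca-2,6-dien-10-yn-1-ol | OC/C(C)=C\CC/C(C)=C/CCC#C | intermediate
9 | (trimethylsilyl)methylmagnesium chloride | C[Si](C)(C)C[Mg]Cl | starting material
10 | vinyl bromide (bromoethene) | C=CBr | starting material
11 | [(1Z,5E,9Z)-11-(chloromagnesiooxy)-6,10-dimethyl-2-[(trimethylsilyl)methyl]undeca-1,5,9-trien-1-yl]copper (not isolated; Cu cis to CH2SiMe3) | Cl[Mg]OC/C(C)=C\CC/C(C)=C/CC/C(C[Si](C)(C)C)=C/[Cu] | intermediate
12 | bromo[(1Z,5E,9Z)-11-(chloromagnesiooxy)-6,10-dimethyl-2-[(trimethylsilyl)methyl]undeca-1,5,9-trien-1-yl]zinc (not isolated) | Cl[Mg]OC/C(C)=C\CC/C(C)=C/CC/C(C[Si](C)(C)C)=C/[Zn]Br | intermediate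
13 | (2Z,6E,10Z)-2,6-dimethyl-10-[(trimethylsilyl)methyl]trideca-2,6,10,12-tetraen-1-ol | OC/C(C)=C\CC/C(C)=C/CC/C(C[Si](C)(C)C)=C/C=C | intermediate
14 | 3-bromofuran-2(5H)-one | O=C1OCC=C1Br | starting material
15 | 9-[(3Z,7E,11Z)-13-(9-borabicyclo[3.3.1]nonan-9-yloxy)-8,12-dimethyl-4-[(trimethylsilyl)methyl]trideca-3,7,11-trien-1-yl]-9-borabicyclo[3.3.1]nonane (not isolated) | C1CCC2CCCC1B2OC/C(C)=C\CC/C(C)=C/CC/C(C[Si](C)(C)C)=C/CCB1C2CCCC1CCC2 | intermediate
16 | 3-[(3Z,7E,11Z)-13-hydroxy-8,12-dimethyl-4-[(trimethylsilyl)methyl]trideca-3,7,11-trien-1-yl]furan-2(5H)-one | OC/C(C)=C\CC/C(C)=C/CC/C(C[Si](C)(C)C)=C/CCC1=CCOC1=O | intermediate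
17 | 3-[(3Z,7E)-10-[(2R,3S)-3-(hydroxymethyl)-3-methyloxiran-2-yl]-8-methyl-4-[(trimethylsilyl)methyl]deca-3,7-dien-1-yl]furan-2(5H)-one | OC[C@]1(C)O[C@@H]1CC/C(C)=C/CC/C(C[Si](C)(C)C)=C/CCC1=CCOC1=O | intermediate
18 | O-dichloroaluminium alkoxide of 17 (Cl2Al–O–CH2 on the quaternary oxirane carbon; not isolated) | Cl[Al](Cl)OC[C@]1(C)O[C@@H]1CC/C(C)=C/CC/C(C[Si](C)(C)C)=C/CCC1=CCOC1=O | intermediate
19 | 14-deoxyandrographolide, (3R,4R,5S,9R,10S)-3,19-dihydroxylabda-8(17),13-dien-16,15-olide (trans-decalin; equatorial 3-OH, axial 4-CH2OH and the C10 methyl on one face, H5 and H9 on the other) | C=C1CC[C@@H]2[C@](C)(CO)[C@H](O)CC[C@@]2(C)[C@@H]1CCC1=CCOC1=O | intermediate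
20 | (3R,4R,5S,7S,9S,10S)-3,7,19-trihydroxylabda-8(17),13-dien-16,15-olide (7-OH axial, trans to the C10 methyl) | C=C1[C@@H](O)C[C@@H]2[C@](C)(CO)[C@H](O)CC[C@@]2(C)[C@@H]1CCC1=CCOC1=O | intermediate
21 | (3R,4R,5S,9S,10R)-3,19-dihydroxy-7-oxolabda-8(17),13-dien-16,15-olide | C=C1C(=O)C[C@@H]2[C@](C)(CO)[C@H](O)CC[C@@]2(C)[C@@H]1CCC1=CCOC1=O | intermediate
22 | (3R,4R,5S,7R,9S,10S)-3,7,19-trihydroxylabda-8(17),13-dien-16,15-olide (7-OH equatorial, cis to the C10 methyl) | C=C1[C@H](O)C[C@@H]2[C@](C)(CO)[C@H](O)CC[C@@]2(C)[C@@H]1CCC1=CCOC1=O | target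

## Step count and risks

Total step count: 11. Longest linear sequence: 11 steps, from geranyl chloride 1 to 22; all other inputs are purchased.

The three steps most likely to fail are steps 8, 5 and 6.

**Step 8.** The bicyclization is run on a free 2,3-epoxy alcohol next to a Lewis-basic butenolide, so pinacol-type rearrangement of the oxirane or an interrupted cyclization could compete. The fallback is a protected-substrate approach that sets out from 17. The primary hydroxyl is silylated (t-BuMe2SiCl, imidazole, CH2Cl2) to give the tert-butyldimethylsilyl ether of 17 F1. This ordinary silyl-ether epoxide is cyclized with MeAlCl2 (CH2Cl2, −78 °C) to 19-O-(tert-butyldimethylsilyl)-14-deoxyandrographolide F2. HF·pyridine (THF, 0 °C) then cleaves the silyl ether, and the route is rejoined at 19.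

**Step 5.** Me3SiCH2Cu is a sluggish carbocupration partner, and three metals are relayed in one flask. The fallback builds the same allylsilane by directed trans-hydroalumination and cross-coupling, and sets out from 8.
- The hydroxyl is protected (t-BuMe2SiCl, imidazole) as the tert-butyldimethylsilyl ether of 8 F3.
- The alkyne is hydroxymethylated (n-BuLi, then (CH2O)n, THF) to the propargylic alcohol F4.
- NaAlH2(OCH2CH2OMe)2 (THF, 0 °C) followed by I2 at −78 °C gives the Z 3-iodo allylic alcohol F5, with iodine cis to CH2OH.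
- Kumada coupling with Me3SiCH2MgCl and Pd(PPh3)4 (THF) proceeds with retention to the allylsilane allylic alcohol F6.
- MnO2 oxidizes this to the enal F7.
- Wittig methylenation (Ph3PCH3Br, KOt-Bu, THF) gives the silyl-protected dienylsilane F8.
- Bu4NF buffered with AcOH (THF, 0 °C) removes the silyl ether, and the route is rejoined at 13.

**Step 6.** The α-bromobutenolide 14 and the coupled butenolide are base-sensitive under Suzuki conditions. The fallback is a masked-butenolide approach that sets out from 13 and 14. Bromide 14 is converted with i-Pr3SiOSO2CF3 and Et3N (CH2Cl2, 0 °C) into 3-bromo-2-[(triisopropylsilyl)oxy]furan F9, an aromatic, base-stable bromide. F9 is coupled with borane 15, made from 13 and 9-BBN as before (Pd(PPh3)4, aq. K3PO4, THF, 60 °C), to give the 3-alkyl-2-silyloxyfuran F10. Bu4NF with AcOH (THF, 0 °C), then Et3N to equilibrate to the conjugated 2(5H)-isomer, releases the butenolide, and the route is rejoined at 16.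

## Further compounds

F1 | step 8 | tert-butyldimethylsilyl ether of 17, 3-[(3Z,7E)-10-[(2R,3S)-3-({[tert-butyl(dimethyl)silyl]oxy}methyl)-3-methyloxiran-2-yl]-8-methyl-4-[(trimethylsilyl)methyl]deca-3,7-dien-1-yl]furan-2(5H)-one | CC(C)(C)[Si](C)(C)OC[C@]1(C)O[C@@H]1CC/C(C)=C/CC/C(C[Si](C)(C)C)=C/CCC1=CCOC1=O
F2 | step 8 | 19-O-(tert-butyldimethylsilyl)-14-deoxyandrographolide | C=C1CC[C@@H]2[C@](C)(CO[Si](C)(C)C(C)(C)C)[C@H](O)CC[C@@]2(C)[C@@H]1CCC1=CCOC1=O
F3 | step 5 | tert-butyldimethylsilyl ether of 8, tert-butyl{[(2Z,6E)-2,6-dimethylundeca-2,6-dien-10-yn-1-yl]oxy}dimethylsilane | CC(C)(C)[Si](C)(C)OC/C(C)=C\CC/C(C)=C/CCC#C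
F4 | step 5 | propargylic alcohol, (6E,10Z)-12-{[tert-butyl(dimethyl)silyl]oxy}-7,11-dimethyldodeca-6,10-dien-2-yn-1-ol | CC(C)(C)[Si](C)(C)OC/C(C)=C\CC/C(C)=C/CCC#CCO
F5 | step 5 | Z 3-iodo allylic alcohol, (2Z,6E,10Z)-12-{[tert-butyl(dimethyl)silyl]oxy}-3-iodo-7,11-dimethyldodeca-2,6,10-trien-1-ol | CC(C)(C)[Si](C)(C)OC/C(C)=C\CC/C(C)=C/CC/C(I)=C/CO
F6 | step 5 | allylsilane allylic alcohol, (2Z,6E,10Z)-12-{[tert-butyl(dimethyl)silyl]oxy}-7,11-dimethyl-3-[(trimethylsilyl)methyl]dodeca-2,6,10-trien-1-ol | CC(C)(C)[Si](C)(C)OC/C(C)=C\CC/C(C)=C/CC/C(C[Si](C)(C)C)=C/CO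
F7 | step 5 | enal, (2Z,6E,10Z)-12-{[tert-butyl(dimethyl)silyl]oxy}-7,11-dimethyl-3-[(trimethylsilyl)methyl]dodeca-2,6,10-trienal | CC(C)(C)[Si](C)(C)OC/C(C)=C\CC/C(C)=C/CC/C(C[Si](C)(C)C)=C/C=O
F8 | step 5 | silyl-protected dienylsilane, tert-butyl{[(2Z,6E,10Z)-2,6-dimethyl-10-[(trimethylsilyl)methyl]trideca-2,6,10,12-tetraen-1-yl]oxy}dimethylsilane | CC(C)(C)[Si](C)(C)OC/C(C)=C\CC/C(C)=C/CC/C(C[Si](C)(C)C)=C/C=C
F9 | step 6 | 3-bromo-2-[(triisopropylsilyl)oxy]furan | CC(C)[Si](Oc1occc1Br)(C(C)C)C(C)C
F10 | step 6 | 3-alkyl-2-silyloxyfuran, (2Z,6E,10Z)-2,6-dimethyl-13-{2-[(triisopropylsilyl)oxy]furan-3-yl}-10-[(trimethylsilyl)methyl]trideca-2,6,10-trien-1-ol | OC/C(C)=C\CC/C(C)=C/CC/C(C[Si](C)(C)C)=C/CCc1ccoc1O[Si](C(C)C)(C(C)C)C(C)C
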